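**Retrosynthetic overview** (chromene numbering: ring A = C4a, C5, C6, C7, C8, C8a; ring B = O1, C2, C3, C4, C4a, C8a)
1. The plan rests on C2 of ring B: it is bonded to O1 and lies β to the C4 ketone, so O1–C2 is cut by a retro-oxa-Michael step to an (E)-crotonoyl group on C4a and a free enol at C8a. C2 is separated from the quaternary C8 by O1 and C8a, so its configuration is given to a chiral amine-thiourea catalyst, and O5 is carried as a methyl ether so that only O8a can close.
2. The crotonoyl group is removed at C4a–C4 (acyl transfer onto the O5-methyl enol ether of the ring A trione), then the O5 methyl.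
3. Ring A is opened at C6–C7 (Dieckmann) to a diketo ester, which comes from 6-methylhept-5-en-2-one and a geranyl(methyl)malonic half-ester. The C8 quaternary centre comes from esterase desymmetrisation of the malonate.
4. Ring order: ring A (step 5), then ring B (step 8); O5 is unmasked last.

Key step: step 8

Remark: the esterase is assumed to hydrolyse the same enantiotopic ester as in 2-methylmalonates with long unbranched chains, which should leave the (R)-half-ester; this sense has to be confirmed before scale-up.
Remark: enolates, carboxylates and ammonium salts that exist only until work-up are treated as forms of the numbered parent compound. Geranyl = (2E)-3,7-dimethylocta-2,6-dien-1-yl; prenyl = 3-methylbut-2-en-1-yl.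

**Step 1**
Reactants: 1 dimethyl 2-methylmalonate; 2 geranyl bromide
Product: 3 dimethyl 2-geranyl-2-methylmalonate
Conditions: NaH, THF, 0 °C; then 2, 0 °C to rt
Reagents that add atoms: none
Why: Malonic ester alkylation, an SN2 reaction of the sodium enolate with a primary allylic bromide, should give the quaternary diester with the (E)-alkene unchanged.

**Step 2**
Reactants: 3 dimethyl 2-geranyl-2-methylmalonate
Product: 4 (2R,4E)-2-(methoxycarbonyl)-2,5,9-trimethyldeca-4,8-dienoic acid
Conditions: pig liver esterase, NaH2PO4/Na2HPO4 buffer pH 7.5, 10% DMSO, 25 °C; citric acid to pH 3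
Reagents that add atoms: water, O
Why: Enzymatic desymmetrisation of a prochiral 2,2-disubstituted dimethyl malonate hydrolyses one enantiotopic ester and so sets the quaternary centre, expected as (R) by analogy with long-chain 2-alkyl-2-methylmalonates.

**Step 3**
Reactants: 4 (2R,4E)-2-(methoxycarbonyl)-2,5,9-trimethyldeca-4,8-dienoic acid
Product: 5 methyl (2S,4E)-2-(chlorocarbonyl)-2,5,9-trimethyldeca-4,8-dienoate (same spatial arrangement as 4; the descriptor changes because COCl outranks CO2Me)
Conditions: 1-chloro-N,N,2-trimethylprop-1-en-1-amine (1.2 equiv), CH2Cl2, 0 °C to rt; evaporate, use crude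
Reagents that add atoms: 1-chloro-N,N,2-trimethylprop-1-en-1-amine, CC(C)=C(Cl)N(C)C
Why: Acid chloride formation with an α-chloroenamine runs under neutral conditions without free HCl, so the trisubstituted alkenes and the methyl ester should survive, and the quaternary α-carbon can neither form a ketene nor racemise.

**Step 4**
Reactants: 5 methyl (2S,4E)-2-(chlorocarbonyl)-2,5,9-trimethyldeca-4,8-dienoate; 6 6-methylhept-5-en-2-one
Product: 7 methyl (2R)-2-geranyl-2,9-dimethyl-3,5-dioxodec-8-enoate (drawn as the diketone)
Conditions: 6 (2.2 equiv), LiN(i-Pr)2 (2.2 equiv), THF, −78 °C; then 5, −78 to −30 °C; aq NH4Cl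
Reagents that add atoms: none
Why: Kinetic deprotonation of the methyl ketone at CH3 and C-acylation of the lithium enolate by the acid chloride (crossed Claisen-type acylation) should give the 1,3-diketone, the second equivalent of enolate taking up its acidic proton; any product from the internal enolate would lead to the enantiomeric ring and is removed by chromatography here.

**Step 5**
Reactants: 7 methyl (2R)-2-geranyl-2,9-dimethyl-3,5-dioxodec-8-enoate
Product: 8 (6R)-6-geranyl-3-hydroxy-6-methyl-2-prenylcyclohex-2-ene-1,5-dione (one enol form of the ring A 1,3,5-trione)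
Conditions: LiN(i-Pr)2 (3 equiv), THF, −78 to 0 °C; cold 1 M HCl
Reagents that add atoms: none
Why: Dieckmann condensation of the 1,3-diketone dianion through its terminal carbon (C6) onto the methyl ester closes ring A (6-exo-trig, new C6–C7 bond), driven by the stabilised trione enolate; the quaternary centre is not enolisable and keeps its configuration.

**Step 6**
Reactants: 8 (6R)-6-geranyl-3-hydroxy-6-methyl-2-prenylcyclohex-2-ene-1,5-dione
Product: 9 (6R)-6-geranyl-3-methoxy-6-methyl-2-prenylcyclohex-2-ene-1,5-dione (O5 methyl ether, one tautomer drawn)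
Conditions: MeOH, HC(OMe)3 (3 equiv, water scavenger), camphorsulfonic acid (5 mol%), rt; Et3N quench
Reagents that add atoms: methanol, CO
Why: Acid-catalysed enol etherification under thermodynamic control (a vinylogous Fischer esterification) should place the methyl on the C5 oxygen, the only ring carbonyl not flanked by the quaternary C8, as is known for 4,4-disubstituted cyclohexane-1,3-diones.

**Step 7**
Reactants: 9 (6R)-6-geranyl-3-methoxy-6-methyl-2-prenylcyclohex-2-ene-1,5-dione; 10 (E)-but-2-enoyl chloride (crotonoyl chloride)
Product: 12 (6R)-4-[(2E)-but-2-enoyl]-6-geranyl-5-hydroxy-3-methoxy-6-methyl-2-prenylcyclohexa-2,4-dien-1-one, via enol crotonate 11 (not isolated)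
Conditions: 4-(dimethylamino)pyridine (DMAP, 2.2 equiv), CH2Cl2, 0 °C, slow addition of 10; then rt to 40 °C; cold 0.5 M HCl wash
Reagents that add atoms: none
Why: O-acylation of the enol followed by DMAP-mediated O-to-C acyl migration (Steglich-type rearrangement, as in 2-acylcyclohexane-1,3-dione synthesis) should deliver the acyl group to C4a, the only carbon whose acylation gives an enolisable, chelated and acidic tricarbonyl, while acylation at C6 is reversible; a pyridine base instead of a trialkylamine avoids deconjugation through the vinylketene.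

**Step 8**
Reactants: 12 (6R)-4-[(2E)-but-2-enoyl]-6-geranyl-5-hydroxy-3-methoxy-6-methyl-2-prenylcyclohexa-2,4-dien-1-one
Product: 13 (2S,8R)-8-geranyl-5-methoxy-2,8-dimethyl-6-prenyl-2,3-dihydro-4H-chromene-4,7(8H)-dione
Conditions: N-[3,5-bis(trifluoromethyl)phenyl]-N'-[(8α,9S)-6'-methoxycinchonan-9-yl]thiourea (quinine-derived, 10–20 mol%), toluene, 0 °C to rt
Reagents that add atoms: none
Why: Proposed new method: the quinuclidine nitrogen of the catalyst deprotonates the acidic C8a enol while the thiourea hydrogen-bonds the crotonoyl carbonyl, so the enolate oxygen adds to C2 of the (E)-enone inside a chiral ion pair and the C3 enolate is then protonated by the ammonium ion, forming O1–C2. The closest known reaction is the amine-thiourea-catalysed asymmetric intramolecular oxa-Michael addition of 2'-hydroxyaryl enones to flavanones and 2-alkylchromanones; what is new is that the nucleophile is the enol oxygen of a non-aromatic vinylogous acid and not a phenol. Ring B closes in the 6-endo-trig mode. The C2 stereocentre is set by the catalyst alone (the quinine-derived catalyst is proposed for the 2S face, with its quinidine-derived pseudo-enantiomer as the alternative), because C8 lies four bonds away across O1 and C8a and gives no useful bias, and C8 itself is quaternary and untouched. The step needs regioselectivity between the enol oxygens and face selectivity at C2: the O5 methyl ether leaves O8a as the only free enol oxygen, and the single (E)-geometry of the enone from step 7 gives one ion-pair geometry for the catalyst to discriminate. The neutral product should release the catalyst, and any (2R,8R) epimer can be separated, reopened to 12 with 1,8-diazabicyclo[5.4.0]undec-7-ene (retro-oxa-Michael, E1cB, the opened enol being trapped as its salt) and resubmitted, so the material converges on 13.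

**Step 9**
Reactants: 13 (2S,8R)-8-geranyl-5-methoxy-2,8-dimethyl-6-prenyl-2,3-dihydro-4H-chromene-4,7(8H)-dione
Product: 14 (2S,8R)-8-geranyl-5-hydroxy-2,8-dimethyl-6-prenyl-2,3-dihydro-4H-chromene-4,7(8H)-dione (target)
Conditions: LiCl (5 equiv), DMF, 100 °C; then cold 0.5 M HCl
Reagents that add atoms: none
Why: SN2 demethylation of the vinylogous methyl ester by chloride (Krapcho-type O-alkyl cleavage) releases the stabilised anion of the C5–C6–C7 vinylogous acid; attack at methyl should be far faster than at the secondary C2, and no base strong enough to deprotonate C3 is present, so ring B and the C2 centre should stay intact.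

**Compound list**
1 | dimethyl 2-methylmalonate | COC(=O)C(C)C(=O)OC | starting material
2 | geranyl bromide, (2E)-1-bromo-3,7-dimethylocta-2,6-diene | CC(C)=CCC/C(C)=C/CBr | starting material
3 | dimethyl 2-geranyl-2-methylmalonate | CC(C)=CCC/C(C)=C/CC(C)(C(=O)OC)C(=O)OC | intermediate
4 | (2R,4E)-2-(methoxycarbonyl)-2,5,9-trimethyldeca-4,8-dienoic acid | CC(C)=CCC/C(C)=C/C[C@@](C(=O)O)(C)C(=O)OC | intermediate
5 | methyl (2S,4E)-2-(chlorocarbonyl)-2,5,9-trimethyldeca-4,8-dienoate | CC(C)=CCC/C(C)=C/C[C@@](C(=O)Cl)(C)C(=O)OC | intermediate
6 | 6-methylhept-5-en-2-one | CC(=O)CCC=C(C)C | starting material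
7 | methyl (2R)-2-geranyl-2,9-dimethyl-3,5-dioxodec-8-enoate | CC(C)=CCC/C(C)=C/C[C@@](C(=O)CC(=O)CCC=C(C)C)(C)C(=O)OC | intermediate
8 | (6R)-6-geranyl-3-hydroxy-6-methyl-2-prenylcyclohex-2-ene-1,5-dione (enol form of the trione) | CC(C)=CCC/C(C)=C/C[C@@]1(C)C(=O)C(CC=C(C)C)=C(O)CC1=O | intermediate
9 | (6R)-6-geranyl-3-methoxy-6-methyl-2-prenylcyclohex-2-ene-1,5-dione | CC(C)=CCC/C(C)=C/C[C@@]1(C)C(=O)C(CC=C(C)C)=C(OC)CC1=O | intermediate
10 | (E)-but-2-enoyl chloride | C/C=C/C(=O)Cl | starting material
11 | (6R)-6-geranyl-3-methoxy-6-methyl-5-oxo-4-prenylcyclohexa-1,3-dien-1-yl (2E)-but-2-enoate (O8a enol crotonate, not isolated) | CC(C)=CCC/C(C)=C/C[C@@]1(C)C(=O)C(CC=C(C)C)=C(OC)C=C1OC(=O)/C=C/C | intermediate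
12 | (6R)-4-[(2E)-but-2-enoyl]-6-geranyl-5-hydroxy-3-methoxy-6-methyl-2-prenylcyclohexa-2,4-dien-1-one | CC(C)=CCC/C(C)=C/C[C@@]1(C)C(=O)C(CC=C(C)C)=C(OC)C(C(=O)/C=C/C)=C1O | intermediate
13 | (2S,8R)-8-geranyl-5-methoxy-2,8-dimethyl-6-prenyl-2,3-dihydro-4H-chromene-4,7(8H)-dione | CC(C)=CCC/C(C)=C/C[C@@]1(C)C(=O)C(CC=C(C)C)=C(OC)C2=C1O[C@@H](C)CC2=O | intermediate
14 | (2S,8R)-8-geranyl-5-hydroxy-2,8-dimethyl-6-prenyl-2,3-dihydro-4H-chromene-4,7(8H)-dione | CC(C)=CCC/C(C)=C/C[C@@]1(C)C(=O)C(CC=C(C)C)=C(O)C2=C1O[C@@H](C)CC2=O | target

**Step count**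
Total steps: 9. Longest linear sequence: 9 steps (from 1 to 14).

**Steps most likely to fail**

Step 8 (proposed new method). The catalyst may discriminate the two faces of the enone poorly, or turnover may stall because the acidic enol holds the catalyst amine as an unreactive ion pair. The fallback uses known chemistry and sets out from 12. Closure with an achiral base (NaOAc, EtOH, 60 °C) should give 13 together with (2R,8R)-8-geranyl-5-methoxy-2,8-dimethyl-6-prenyl-2,3-dihydro-4H-chromene-4,7(8H)-dione F1. The two are diastereomers and would be separated by chromatography or preparative HPLC. The unwanted epimer is reopened to 12 with 1,8-diazabicyclo[5.4.0]undec-7-ene in THF and put through the closure again. The route is rejoined at 13.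

Step 6. Etherification may occur at O8a or O7 and not at O5, or the acid may start to cyclise the prenyl group onto an enol oxygen. The fallback sets out from acid chloride 5 and installs the O5 methyl by construction.
- 6-Methylhept-5-en-1-yne F2 is made from 5-bromo-2-methylpent-2-ene and LiC≡CH·H2NCH2CH2NH2 in DMSO.
- Coupling of this alkyne with 5 (PdCl2(PPh3)2, CuI, Et3N, THF; acyl Sonogashira coupling) gives methyl (2R)-2-geranyl-2,9-dimethyl-3-oxodec-8-en-4-ynoate F3.
- Conjugate addition of methanol (MeOH, catalytic PBu3) can place the methoxy group only on the β-carbon, giving methyl (2R,4E)-2-geranyl-5-methoxy-2,9-dimethyl-3-oxodeca-4,8-dienoate F4.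
- Deprotonation at the γ-CH2 (KN(SiMe3)2, 2.2 equiv, THF, −78 to 0 °C) and attack of the dienolate on the methyl ester (vinylogous Dieckmann closure) gives ring A with the methyl already on O5.
The route is rejoined at 9.

Step 2. The esterase may hydrolyse the two enantiotopic esters with low selectivity or in the opposite sense, which would erode or invert C8 for the whole route. The fallback sets out from diester 3. Half-saponification (KOH, 1 equiv, MeOH, rt) gives racemic 2-(methoxycarbonyl)-2,5,9-trimethyldeca-4,8-dienoic acid F5. Classical resolution by fractional crystallisation with 1-phenylethylamine (whichever enantiomer gives the less soluble salt of the (R)-acid) gives 1-phenylethylammonium (2R,4E)-2-(methoxycarbonyl)-2,5,9-trimethyldeca-4,8-dienoate F6. Dilute HCl releases the (R)-acid. The (S)-acid from the mother liquor is re-esterified (Me3SiCHN2, MeOH–toluene) to 3 and recycled. The route is rejoined at 4.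

**Further compounds**
F1 | step 8 | (2R,8R)-8-geranyl-5-methoxy-2,8-dimethyl-6-prenyl-2,3-dihydro-4H-chromene-4,7(8H)-dione | CC(C)=CCC/C(C)=C/C[C@@]1(C)C(=O)C(CC=C(C)C)=C(OC)C2=C1O[C@H](C)CC2=O
F2 | step 6 | 6-methylhept-5-en-1-yne | C#CCCC=C(C)C
F3 | step 6 | methyl (2R)-2-geranyl-2,9-dimethyl-3-oxodec-8-en-4-ynoate | CC(C)=CCC/C(C)=C/C[C@@](C(=O)C#CCCC=C(C)C)(C)C(=O)OC
F4 | step 6 | methyl (2R,4E)-2-geranyl-5-methoxy-2,9-dimethyl-3-oxodeca-4,8-dienoate | CC(C)=CCC/C(C)=C/C[C@@](C(=O)/C=C(/OC)CCC=C(C)C)(C)C(=O)OC
F5 | step 2 | racemic 2-(methoxycarbonyl)-2,5,9-trimethyldeca-4,8-dienoic acid | CC(C)=CCC/C(C)=C/CC(C)(C(=O)O)C(=O)OC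
F6 | step 2 | 1-phenylethylammonium (2R,4E)-2-(methoxycarbonyl)-2,5,9-trimethyldeca-4,8-dienoate (single-enantiomer cation, drawn without its configuration) | CC(C)=CCC/C(C)=C/C[C@@](C(=O)[O-])(C)C(=O)OC.CC([NH3+])c1ccccc1
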